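**Retrosynthetic overview**
Target 14 (5R) ⇐ N-oxidation of pyridine 13 ⇐ O-4 methylation of 4-pyridone 12 ⇐ hydrogenation of the C7=C8 alkene of dihydroquinolinone 11.
11 ⇐ one-flask asymmetric [3+3] annulation that forms C4a–C5 and C7–C8 from 3-methoxy-2,6-dimethylpyridin-4(1H)-one 3 (C,C-1,3-dinucleophile) and (E)-8-phenyloct-2-enal 7 (1,3-dielectrophile).
Enabling feature: the C-4 oxygen of the pyridine ring, held at the 4-pyridone level. The N1–C8a=C4a–C4=O enaminone makes ring carbon C-4a (the only unsubstituted one) nucleophilic and the methyl on C-8a (future C-8) vinylogously enolisable; the same oxygen later becomes the 4-OMe.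
Ring order: the pyridine ring is bought as symmetric 2,6-dimethyl-4-pyridone 1 and desymmetrised to 3 by bromination/methoxylation; the carbocycle is built onto it in the key step; 7 comes from 6-phenylhexan-1-ol 4 by oxidation and Wittig olefination.

Key step: step 5

Assumption: the (S)-diarylprolinol silyl ether is taken to follow its usual model for E-enals (addition to the β-carbon anti to the C(Ph)2OSiMe3 group), which corresponds to 5R here; if the sense were opposite, the (R)-catalyst would be used with nothing else changed.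

**Step 1**
Reactants: 1 2,6-dimethylpyridin-4(1H)-one
Product: 2 3-bromo-2,6-dimethylpyridin-4(1H)-one
Conditions: NBS (1.0 equiv), DMF, 0 °C to rt
Reagents that add atoms: N-bromosuccinimide, O=C1CCC(=O)N1Br
Why: Electrophilic aromatic bromination at the enaminone α-carbon of a 4-pyridone; the two α-positions are equivalent and the first bromine deactivates the ring, so one equivalent should stop at the monobromide.

**Step 2**
Reactants: 2 3-bromo-2,6-dimethylpyridin-4(1H)-one
Product: 3 3-methoxy-2,6-dimethylpyridin-4(1H)-one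
Conditions: NaOMe (5 equiv), CuBr (15 mol%), MeOH/DMF, 110 °C, sealed vessel
Reagents that add atoms: sodium methoxide, [Na+].[O-]C
Why: Ullmann-type methoxylation catalysed by monovalent copper of an aryl bromide ortho to an oxido group, the reaction type that turns ortho-bromophenolates into guaiacol-type ethers.

**Step 3**
Reactants: 4 6-phenylhexan-1-ol
Product: 5 6-phenylhexanal
Conditions: TEMPO (1 mol%), KBr (10 mol%), NaOCl (1.1 equiv), NaHCO3, CH2Cl2/H2O, 0 °C
Reagents that add atoms: none
Why: Anelli oxidation of a primary aliphatic alcohol should stop at the aldehyde under buffered two-phase conditions.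

**Step 4**
Reactants: 5 6-phenylhexanal; 6 (triphenylphosphoranylidene)acetaldehyde
Product: 7 (E)-8-phenyloct-2-enal
Conditions: 6 (1.1 equiv), toluene, 80 °C
Reagents that add atoms: none
Why: Wittig olefination with a formyl-stabilised ylide should give the E-enal.

**Step 5**
Reactants: 3 3-methoxy-2,6-dimethylpyridin-4(1H)-one; 7 (E)-8-phenyloct-2-enal
Product: 11 (5R)-3-methoxy-2-methyl-5-(5-phenylpentyl)-5,6-dihydroquinolin-4(1H)-one, via Michael adduct aldehyde 8 (not isolated), via pyranopyridine lactol 9 (not isolated), via aldol 10 (not isolated)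
Conditions: (S)-α,α-diphenylprolinol trimethylsilyl ether (20 mol%), PhCO2H (40 mol%), 7 (1.3 equiv, added slowly), MeCN, rt; then 4 Å MS, 75 °C, same flask
Reagents that add atoms: none
Why: Proposed new method: the secondary amine turns enal 7 into its E-iminium ion, the enaminone α-carbon of pyridone 3 (its only unsubstituted ring carbon, the future C-4a) adds to the β-carbon in a Friedel–Crafts-type conjugate addition to give aldehyde 8 (resting as lactol 9), and on heating the amine re-activates the aldehyde carbon (future C-7) as an iminium ion that is attacked by the 6-methyl carbon (future C-8) through the exocyclic enamine tautomer of the 2-methyl-4-pyridone, after which aldol 10 (or its amine equivalent) eliminates to the C7=C8 alkene of 11. The closest known reaction types are the diarylprolinol silyl ether catalysed Friedel–Crafts alkylation of enals by naphthols and 4-hydroxycoumarins, the one-flask Michael addition/aldol condensation of β-keto esters with enals to cyclohexenones under the same catalysts, and the amine-promoted condensation of 2-methyl-4-pyridones and 2-methyl-4-quinolones with aldehydes at the methyl group; new is a 4-pyridone as C,C-1,3-dinucleophile. The only ring closed is the carbocycle C4a–C5–C6–C7–C8–C8a, by a formal [3+3] annulation in which the first bond is made between the two components and the ring closes in a 6-(enolendo)-exo-trig vinylogous aldol (Mannich-type) addition. The C-5 stereocentre is set in the first bond formation by the catalyst, whose C(Ph)2OSiMe3 group covers one face of the s-trans E-iminium ion so that the pyridone adds to the open face (5R with the S catalyst), and it is not touched by the condensation. The step needs C- over N- or O-alkylation (the nitrogen is flanked by two methyl groups and hetero-Michael adducts revert), 1,4- over 1,2-addition (bulky secondary amine), and condensation of the 6- and not the 2-methyl group (only the 6-methyl reaches the aldehyde through a six-membered transition state, and the methyl deprotonations are reversible).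

**Step 6**
Reactants: 11 (5R)-3-methoxy-2-methyl-5-(5-phenylpentyl)-5,6-dihydroquinolin-4(1H)-one
Product: 12 (5R)-3-methoxy-2-methyl-5-(5-phenylpentyl)-5,6,7,8-tetrahydroquinolin-4(1H)-one
Conditions: H2 (1 atm), 10% Pd/C, MeOH, rt
Reagents that add atoms: none
Why: Heterogeneous hydrogenation of the conjugated disubstituted C7=C8 alkene should leave the pyridone and phenyl rings intact, and the C-5 stereocentre is not allylic to the alkene.

**Step 7**
Reactants: 12 (5R)-3-methoxy-2-methyl-5-(5-phenylpentyl)-5,6,7,8-tetrahydroquinolin-4(1H)-one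
Product: 13 (5R)-3,4-dimethoxy-2-methyl-5-(5-phenylpentyl)-5,6,7,8-tetrahydroquinoline
Conditions: MeI (2 equiv), Ag2CO3 (1.2 equiv), toluene, 50 °C, dark
Reagents that add atoms: iodomethane, CI
Why: Silver-salt O-alkylation of a pyridone; the nitrogen is flanked by the 2-methyl group and the ring CH2 at C-8, so methylation should go to O-4.

**Step 8**
Reactants: 13 (5R)-3,4-dimethoxy-2-methyl-5-(5-phenylpentyl)-5,6,7,8-tetrahydroquinoline
Product: 14 (5R)-3,4-dimethoxy-2-methyl-5-(5-phenylpentyl)-5,6,7,8-tetrahydroquinoline 1-oxide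
Conditions: mCPBA (1.2 equiv), CH2Cl2, 0 °C to rt
Reagents that add atoms: 3-chloroperoxybenzoic acid, OOC(=O)c1cccc(Cl)c1
Why: Peracid N-oxidation of a pyridine; no other group is oxidisable and the stereocentre is not involved.

**Compound list**
1 | 2,6-dimethylpyridin-4(1H)-one | Cc1cc(=O)cc(C)[nH]1 | starting material
2 | 3-bromo-2,6-dimethylpyridin-4(1H)-one | Cc1cc(=O)c(Br)c(C)[nH]1 | intermediate
3 | 3-methoxy-2,6-dimethylpyridin-4(1H)-one | COc1c(C)[nH]c(C)cc1=O | intermediate
4 | 6-phenylhexan-1-ol | OCCCCCCc1ccccc1 | starting material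
5 | 6-phenylhexanal | O=CCCCCCc1ccccc1 | intermediate
6 | (triphenylphosphoranylidene)acetaldehyde | O=CC=P(c1ccccc1)(c1ccccc1)c1ccccc1 | starting material
7 | (E)-8-phenyloct-2-enal | O=C/C=C/CCCCCc1ccccc1 | intermediate
8 | (3R)-3-(5-methoxy-2,6-dimethyl-4-oxo-1,4-dihydropyridin-3-yl)-8-phenyloctanal | O=CC[C@@H](CCCCCc1ccccc1)c1c(C)[nH]c(C)c(OC)c1=O | intermediate
9 | (4R)-8-methoxy-5,7-dimethyl-4-(5-phenylpentyl)-3,4-dihydro-2H-pyrano[3,2-c]pyridin-2-ol (both C-2 epimers) | COc1c(C)nc(C)c2[C@H](CCCCCc3ccccc3)CC(O)Oc12 | intermediate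
10 | (5R)-7-hydroxy-3-methoxy-2-methyl-5-(5-phenylpentyl)-5,6,7,8-tetrahydroquinolin-4(1H)-one (both C-7 epimers) | COc1c(C)[nH]c2c(c1=O)[C@H](CCCCCc1ccccc1)CC(O)C2 | intermediate
11 | (5R)-3-methoxy-2-methyl-5-(5-phenylpentyl)-5,6-dihydroquinolin-4(1H)-one | COc1c(C)[nH]c2c(c1=O)[C@H](CCCCCc1ccccc1)CC=C2 | intermediate
12 | (5R)-3-methoxy-2-methyl-5-(5-phenylpentyl)-5,6,7,8-tetrahydroquinolin-4(1H)-one | COc1c(C)[nH]c2c(c1=O)[C@H](CCCCCc1ccccc1)CCC2 | intermediate
13 | (5R)-3,4-dimethoxy-2-methyl-5-(5-phenylpentyl)-5,6,7,8-tetrahydroquinoline | COc1c(OC)c(C)nc2c1[C@H](CCCCCc1ccccc1)CCC2 | intermediate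
14 | (5R)-3,4-dimethoxy-2-methyl-5-(5-phenylpentyl)-5,6,7,8-tetrahydroquinoline 1-oxide | COc1c(OC)c(C)[n+]([O-])c2c1[C@H](CCCCCc1ccccc1)CCC2 | target

**Totals**
Total step count: 8. Longest linear sequence: 6 steps (steps 1, 2, 5, 6, 7, 8, from 1).

**Steps most likely to fail**

1. Step 5 (proposed new method). The carbon nucleophilicity of the pyridone may be too low, so that self-condensation of the enal through its dienamine outruns the conjugate addition. Hetero-Michael addition at N or O may compete, the sequence may stall at the lactol stage because the vinylogous condensation is slow, and enantiopurity may erode through reversible addition on heating.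
Fallback with known chemistry, setting out from 3 and returning at 13 (bypassing 11 and 12). Bromination of the free ring position (NBS, DMF) should give 3-bromo-5-methoxy-2,6-dimethylpyridin-4(1H)-one F1. O-methylation (MeI, Ag2CO3) should give 3-bromo-4,5-dimethoxy-2,6-dimethylpyridine F2. Miyaura borylation (B2pin2, Pd(dppf)Cl2, KOAc, dioxane, 90 °C) should give 3,4-dimethoxy-2,6-dimethyl-5-(4,4,5,5-tetramethyl-1,3,2-dioxaborolan-2-yl)pyridine F3. Rhodium-catalysed asymmetric 1,4-addition of F3 to enal 7 ([RhCl(C2H4)2]2, chiral bicyclic diene ligand of the enantiomeric series that gives 3R, KOH, dioxane/H2O) should give (3R)-3-(4,5-dimethoxy-2,6-dimethylpyridin-3-yl)-8-phenyloctanal F4. The classical 2-picoline/aldehyde condensation, run intramolecularly (Ac2O/AcOH, 120 °C), should close the ring at the 6-methyl group to (5R)-3,4-dimethoxy-2-methyl-5-(5-phenylpentyl)-5,6-dihydroquinoline F5. Hydrogenation (H2, 10% Pd/C) then gives 13.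

2. Step 7. Methylation may go to nitrogen, or the 4-methoxypyridine formed may be quaternised and then lose the O-methyl group (net O-to-N methyl migration).
Fallback setting out from 12 and returning at 14 (bypassing 13). Deoxychlorination (POCl3, 90 °C) should give (5R)-4-chloro-3-methoxy-2-methyl-5-(5-phenylpentyl)-5,6,7,8-tetrahydroquinoline F6. N-oxidation (mCPBA) should give (5R)-4-chloro-3-methoxy-2-methyl-5-(5-phenylpentyl)-5,6,7,8-tetrahydroquinoline 1-oxide F7. Nucleophilic aromatic substitution at C-4, activated by the N-oxide (NaOMe, MeOH, reflux), then gives 14.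

3. Step 2. Oxidative addition may stall on the electron-rich, copper-binding pyridin-4-olate, or protodebromination may take over.
Fallback setting out from 1 and returning at 3. Elbs persulfate oxidation (K2S2O8, aq NaOH, rt) should give 2,6-dimethyl-4-oxo-1,4-dihydropyridin-3-yl hydrogen sulfate F8, hydrolysed with hot dilute H2SO4 to 3-hydroxy-2,6-dimethylpyridin-4(1H)-one F9. Methylation of the more acidic 3-OH (MeI, 1 equiv K2CO3, acetone) then gives 3.

**Further compounds**
F1 | step 5 | 3-bromo-5-methoxy-2,6-dimethylpyridin-4(1H)-one | COc1c(C)[nH]c(C)c(Br)c1=O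
F2 | step 5 | 3-bromo-4,5-dimethoxy-2,6-dimethylpyridine | COc1c(C)nc(C)c(Br)c1OC
F3 | step 5 | 3,4-dimethoxy-2,6-dimethyl-5-(4,4,5,5-tetramethyl-1,3,2-dioxaborolan-2-yl)pyridine | COc1c(C)nc(C)c(B2OC(C)(C)C(C)(C)O2)c1OC
F4 | step 5 | (3R)-3-(4,5-dimethoxy-2,6-dimethylpyridin-3-yl)-8-phenyloctanal | O=CC[C@@H](CCCCCc1ccccc1)c1c(C)nc(C)c(OC)c1OC
F5 | step 5 | (5R)-3,4-dimethoxy-2-methyl-5-(5-phenylpentyl)-5,6-dihydroquinoline | COc1c(OC)c(C)nc2c1[C@H](CCCCCc1ccccc1)CC=C2
F6 | step 7 | (5R)-4-chloro-3-methoxy-2-methyl-5-(5-phenylpentyl)-5,6,7,8-tetrahydroquinoline | COc1c(C)nc2c(c1Cl)[C@H](CCCCCc1ccccc1)CCC2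
F7 | step 7 | (5R)-4-chloro-3-methoxy-2-methyl-5-(5-phenylpentyl)-5,6,7,8-tetrahydroquinoline 1-oxide | COc1c(C)[n+]([O-])c2c(c1Cl)[C@H](CCCCCc1ccccc1)CCC2
F8 | step 2 | 2,6-dimethyl-4-oxo-1,4-dihydropyridin-3-yl hydrogen sulfate | Cc1cc(=O)c(OS(=O)(=O)O)c(C)[nH]1
F9 | step 2 | 3-hydroxy-2,6-dimethylpyridin-4(1H)-one | Cc1cc(=O)c(O)c(C)[nH]1
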